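**Retrosynthetic overview**

1. Target ⇒ (hydrogenolysis of three benzyl esters; carboxylate alkylation at the ω-carbon) ⇒ ω-chloro lactone dibenzyl ester + (R)-malic acid 4-benzyl ester (from D-aspartic acid 4-benzyl ester).
2. Lactone ⇒ 2,3-dihydrofuran (enol-ether oxidation level) ⇒ acyclic O-vinyl/C-allyl diene: ring-closing metathesis forms the C2=C3 bond of the oxolane ring (lactone locants O1, C2(=O), C3, C4, C5). C2 comes from vinyl acetate and two CH2 groups leave as ethylene.
3. Enabling feature: in the γ-lactone ring, C3 and C4 are unsubstituted CH2 groups and O1 sits on the fully substituted C5. The ring therefore maps onto a 2,2-disubstituted 2,3-dihydrofuran whose only C=C is C2=C3, and with no hydrogen on C5 the enol ether cannot migrate or epimerize that centre.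
4. Diene ⇒ tertiary alcohol ⇒ C5-allylated cis-dioxolanone (temporary ring, self-regeneration of the stereocentre, retention at C5) ⇒ (2R,3S)-3-alkylmalate (Fráter–Seebach alkylation) ⇒ diethyl D-malate + allylic bromide (cross-metathesis).
5. Ring order: temporary 1,3-dioxolan-4-one (step 5, opened in step 7), then the oxolane ring (step 10), oxidized to the lactone in step 11.

Key step: step 10

Assumption: 9-chloronon-1-ene, diethyl D-malate and D-aspartic acid 4-benzyl ester are treated as purchasable; C6 denotes the exocyclic CH next to ring carbon C5.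

**Route**

Step 1
Reactants: 1 9-chloronon-1-ene
Product: 2 (2E)-1-bromo-10-chlorodec-2-ene (minor Z isomer carried along)
Conditions: allyl bromide (5 equiv), second-generation Grubbs catalyst (2 mol%), CH2Cl2, 40 °C
Reagents that add atoms: 3-bromoprop-1-ene (allyl bromide), C=CCBr
Why: Olefin cross-metathesis of a terminal alkene with excess allyl bromide is an established route to allylic bromides, and the alkene geometry is irrelevant because the double bond is hydrogenated in step 3.

Step 2
Reactants: 3 diethyl (2R)-2-hydroxybutanedioate (diethyl D-malate); 2 (2E)-1-bromo-10-chlorodec-2-ene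
Product: 5 diethyl (2R,3S)-3-[(2E)-10-chlorodec-2-en-1-yl]-2-hydroxybutanedioate, via dilithium alkoxide enolate 4 (not isolated)
Conditions: LiN(iPr)2 (2.1 equiv), THF, −78 to −20 °C; 2, −78 to −10 °C; cold 1 M HCl
Reagents that add atoms: none
Why: Fráter–Seebach alkylation: the chelated alkoxide enolate should be alkylated anti to the C2 ester group, setting the new centre as 3S next to the retained 2R carbinol as in the allylation of diethyl malate, and the allylic bromide reacts far faster than the primary chloride.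

Step 3
Reactants: 5 diethyl (2R,3S)-3-[(2E)-10-chlorodec-2-en-1-yl]-2-hydroxybutanedioate
Product: 6 diethyl (2R,3S)-3-(10-chlorodecyl)-2-hydroxybutanedioate
Conditions: H2 (1 atm), 5% Pt/C, EtOAc, rt
Reagents that add atoms: none
Why: Heterogeneous catalytic hydrogenation of the isolated disubstituted alkene should leave the primary C–Cl bond and both stereocentres untouched and removes the E/Z mixture.

Step 4
Reactants: 6 diethyl (2R,3S)-3-(10-chlorodecyl)-2-hydroxybutanedioate
Product: 7 (2R,3S)-3-(10-chlorodecyl)-2-hydroxybutanedioic acid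
Conditions: LiOH·H2O (4 equiv), THF/H2O, 0 °C to rt; 1 M HCl
Reagents that add atoms: lithium hydroxide, [Li+].[OH-]
Why: Ester saponification at or below room temperature is not expected to epimerize the α-branched centre, and the primary chloride is inert to cold aqueous hydroxide.

Step 5
Reactants: 7 (2R,3S)-3-(10-chlorodecyl)-2-hydroxybutanedioic acid
Product: 8 (2S)-2-[(2R,4R)-2-tert-butyl-5-oxo-1,3-dioxolan-4-yl]-12-chlorododecanoic acid (cis-dioxolanone)
Conditions: t-BuCHO (3 equiv), TsOH·H2O (cat.), H2SO4 (cat.), pentane, reflux, Dean–Stark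
Reagents that add atoms: 2,2-dimethylpropanal (pivalaldehyde), CC(C)(C)C=O
Why: Acid-catalysed acetalization of the α-hydroxy acid unit (Seebach self-regeneration-of-stereocentres template) should give the thermodynamically preferred cis five-membered dioxolanone; the new acetal centre (2R) stores the configuration of C5.

Step 6
Reactants: 8 (2S)-2-[(2R,4R)-2-tert-butyl-5-oxo-1,3-dioxolan-4-yl]-12-chlorododecanoic acid
Product: 10 (2S)-2-[(2R,4R)-2-tert-butyl-5-oxo-4-(prop-2-en-1-yl)-1,3-dioxolan-4-yl]-12-chlorododecanoic acid, via dilithium carboxylate enolate 9 (not isolated)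
Conditions: LiN(SiMe3)2 (2.2 equiv), THF, −78 °C; allyl bromide (2 equiv), −78 to −30 °C; 1 M HCl
Reagents that add atoms: 3-bromoprop-1-ene (allyl bromide), C=CCBr
Why: Seebach enolate alkylation: the ring enolate should be allylated on the face anti to the tert-butyl group, so allyl takes the place of the former hydrogen with net retention at C5, while the carboxylate blocks deprotonation at C6.

Step 7
Reactants: 10 (2S)-2-[(2R,4R)-2-tert-butyl-5-oxo-4-(prop-2-en-1-yl)-1,3-dioxolan-4-yl]-12-chlorododecanoic acid
Product: 11 (2R,3S)-3-(10-chlorodecyl)-2-hydroxy-2-(prop-2-en-1-yl)butanedioic acid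
Conditions: LiOH·H2O (4 equiv), THF/H2O, rt; 1 M HCl
Reagents that add atoms: lithium hydroxide, [Li+].[OH-]
Why: Hydroxide attacks the activated acylal carbonyl and the hemiacetal collapses with loss of pivalaldehyde, releasing the tertiary α-hydroxy acid without touching the quaternary centre.

Step 8
Reactants: 11 (2R,3S)-3-(10-chlorodecyl)-2-hydroxy-2-(prop-2-en-1-yl)butanedioic acid
Product: 12 dibenzyl (2R,3S)-3-(10-chlorodecyl)-2-hydroxy-2-(prop-2-en-1-yl)butanedioate
Conditions: BnBr (2.4 equiv), Cs2CO3 (1.2 equiv), DMF, rt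
Reagents that add atoms: benzyl bromide, BrCc1ccccc1
Why: O-alkylation of the cesium carboxylates (SN2) should esterify both acids, while the hindered tertiary hydroxyl and the alkyl chloride do not react under carbonate conditions.

Step 9
Reactants: 12 dibenzyl (2R,3S)-3-(10-chlorodecyl)-2-hydroxy-2-(prop-2-en-1-yl)butanedioate
Product: 13 dibenzyl (2R,3S)-3-(10-chlorodecyl)-2-(ethenyloxy)-2-(prop-2-en-1-yl)butanedioate
Conditions: vinyl acetate (10 equiv), [Ir(cod)Cl]2 (2 mol%), Na2CO3 (0.3 equiv), toluene, 100 °C
Reagents that add atoms: vinyl acetate, CC(=O)OC=C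
Why: Iridium-catalysed transfer vinylation (addition of the iridium alkoxide to vinyl acetate, then β-acetate elimination) is one of the few methods that vinylates tertiary alcohols under nearly neutral conditions, and no stereocentre is involved.

Step 10
Reactants: 13 dibenzyl (2R,3S)-3-(10-chlorodecyl)-2-(ethenyloxy)-2-(prop-2-en-1-yl)butanedioate
Product: 14 benzyl (2R)-2-[(2S)-1-(benzyloxy)-12-chloro-1-oxododecan-2-yl]-2,3-dihydrofuran-2-carboxylate
Conditions: second-generation Grubbs catalyst (5 mol%), 1,4-benzoquinone (10 mol%), toluene (0.005 M), 70 °C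
Reagents that add atoms: none
Why: Ring-closing metathesis: the ruthenium carbene should first engage the terminal allyl olefin to give an alkylidene at the carbon that becomes C3, which undergoes intramolecular [2+2] cycloaddition with the O-vinyl group and cycloreversion, forming C2=C3 and releasing ethylene. The closest known reaction type is the ring-closing metathesis of acyclic vinyl ether/terminal olefin dienes to 2,3-dihydrofurans and glycals with second-generation ruthenium carbenes. The oxolane ring (O1, C2, C3, C4, C5) closes with the new bond as its endocyclic double bond, and five is the only accessible ring size because the two olefins are separated by O1, C5 and C4 only. No stereocentre is created, and C5 and C6 are spectators under the neutral conditions. The step needs initiation at the allyl group rather than at the enol ether (which would hold ruthenium as an unreactive alkoxycarbene) and no double-bond migration. The congested tertiary O-vinyl group and the geminal substitution at C5 favour the first, and benzoquinone with high dilution the second.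

Step 11
Reactants: 14 benzyl (2R)-2-[(2S)-1-(benzyloxy)-12-chloro-1-oxododecan-2-yl]-2,3-dihydrofuran-2-carboxylate
Product: 15 benzyl (2R)-2-[(2S)-1-(benzyloxy)-12-chloro-1-oxododecan-2-yl]-5-oxooxolane-2-carboxylate
Conditions: C5H5NH[CrO3Cl] (pyridinium chlorochromate, 3 equiv), 4 Å molecular sieves, CH2Cl2, rt
Reagents that add atoms: pyridinium chlorochromate, [O-][Cr](=O)(=O)Cl.c1cc[nH+]cc1
Why: Chlorochromate oxidation of cyclic enol ethers (attack at the electron-rich double bond, then hydride shift) is a known conversion of 2,3-dihydrofurans into γ-butyrolactones and should spare the esters, the chloride and both stereocentres.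

Step 12
Reactants: 16 (2R)-2-amino-4-(benzyloxy)-4-oxobutanoic acid (D-aspartic acid 4-benzyl ester)
Product: 17 (2R)-4-(benzyloxy)-2-hydroxy-4-oxobutanoic acid
Conditions: NaNO2 (3 equiv), 1 M H2SO4, 0 °C to rt
Reagents that add atoms: water, O
Why: Diazotization of the α-amino acid with participation of the neighbouring carboxylate and opening by water should give the α-hydroxy acid with net retention (double inversion).

Step 13
Reactants: 15 benzyl (2R)-2-[(2S)-1-(benzyloxy)-12-chloro-1-oxododecan-2-yl]-5-oxooxolane-2-carboxylate; 17 (2R)-4-(benzyloxy)-2-hydroxy-4-oxobutanoic acid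
Product: 18 4-benzyl 1-[(11S)-12-(benzyloxy)-11-{(2R)-2-[(benzyloxy)carbonyl]-5-oxooxolan-2-yl}-12-oxododecyl] (2R)-2-hydroxybutanedioate
Conditions: 17 (1.5 equiv), Cs2CO3 (0.8 equiv), NaI (0.2 equiv), DMF, 60 °C
Reagents that add atoms: none
Why: Carboxylate alkylation (SN2 at the primary carbon after in situ Finkelstein exchange): the cesium carboxylate is far more nucleophilic than the free secondary hydroxyl, so the malate should be attached through its C1 carboxyl only.

Step 14
Reactants: 18 4-benzyl 1-[(11S)-12-(benzyloxy)-11-{(2R)-2-[(benzyloxy)carbonyl]-5-oxooxolan-2-yl}-12-oxododecyl] (2R)-2-hydroxybutanedioate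
Product: 19 (2R)-2-[(1S)-1-carboxy-11-{[(2R)-3-carboxy-2-hydroxypropanoyl]oxy}undecyl]-5-oxooxolane-2-carboxylic acid
Conditions: H2 (1 atm), 10% Pd/C, EtOAc/THF, rt
Reagents that add atoms: none
Why: Catalytic hydrogenolysis should cleave the three benzyl esters while the lactone, the alkyl ester and the secondary alcohol are inert.

**Compound list**

1 | 9-chloronon-1-ene | C=CCCCCCCCCl | starting material
2 | (2E)-1-bromo-10-chlorodec-2-ene | ClCCCCCCC/C=C/CBr | intermediate
3 | diethyl (2R)-2-hydroxybutanedioate (diethyl D-malate) | CCOC(=O)C[C@@H](O)C(=O)OCC | starting material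
4 | dilithium alkoxide enolate of 3 (C2 alkoxide, C3–C4 ester enolate) | CCOC(=O)[C@H]([O-])C=C([O-])OCC.[Li+].[Li+] | intermediate
5 | diethyl (2R,3S)-3-[(2E)-10-chlorodec-2-en-1-yl]-2-hydroxybutanedioate | ClCCCCCCC/C=C/C[C@H](C(=O)OCC)[C@@H](O)C(=O)OCC | intermediate
6 | diethyl (2R,3S)-3-(10-chlorodecyl)-2-hydroxybutanedioate | ClCCCCCCCCCC[C@H](C(=O)OCC)[C@@H](O)C(=O)OCC | intermediate
7 | (2R,3S)-3-(10-chlorodecyl)-2-hydroxybutanedioic acid | ClCCCCCCCCCC[C@H](C(=O)O)[C@@H](O)C(=O)O | intermediate
8 | (2S)-2-[(2R,4R)-2-tert-butyl-5-oxo-1,3-dioxolan-4-yl]-12-chlorododecanoic acid | ClCCCCCCCCCC[C@H](C(=O)O)[C@H]1O[C@@H](C(C)(C)C)OC1=O | intermediate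
9 | dilithium carboxylate enolate of 8 (ring enolate) | ClCCCCCCCCCC[C@H](C(=O)[O-])C1=C([O-])O[C@H](C(C)(C)C)O1.[Li+].[Li+] | intermediate
10 | (2S)-2-[(2R,4R)-2-tert-butyl-5-oxo-4-(prop-2-en-1-yl)-1,3-dioxolan-4-yl]-12-chlorododecanoic acid | ClCCCCCCCCCC[C@H](C(=O)O)[C@@]1(CC=C)O[C@@H](C(C)(C)C)OC1=O | intermediate
11 | (2R,3S)-3-(10-chlorodecyl)-2-hydroxy-2-(prop-2-en-1-yl)butanedioic acid | ClCCCCCCCCCC[C@H](C(=O)O)[C@](O)(CC=C)C(=O)O | intermediate
12 | dibenzyl (2R,3S)-3-(10-chlorodecyl)-2-hydroxy-2-(prop-2-en-1-yl)butanedioate | ClCCCCCCCCCC[C@H](C(=O)OCc1ccccc1)[C@](O)(CC=C)C(=O)OCc1ccccc1 | intermediate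
13 | dibenzyl (2R,3S)-3-(10-chlorodecyl)-2-(ethenyloxy)-2-(prop-2-en-1-yl)butanedioate | ClCCCCCCCCCC[C@H](C(=O)OCc1ccccc1)[C@](OC=C)(CC=C)C(=O)OCc1ccccc1 | intermediate
14 | benzyl (2R)-2-[(2S)-1-(benzyloxy)-12-chloro-1-oxododecan-2-yl]-2,3-dihydrofuran-2-carboxylate | ClCCCCCCCCCC[C@H](C(=O)OCc1ccccc1)[C@@]1(C(=O)OCc2ccccc2)CC=CO1 | intermediate
15 | benzyl (2R)-2-[(2S)-1-(benzyloxy)-12-chloro-1-oxododecan-2-yl]-5-oxooxolane-2-carboxylate | ClCCCCCCCCCC[C@H](C(=O)OCc1ccccc1)[C@@]1(C(=O)OCc2ccccc2)CCC(=O)O1 | intermediate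
16 | (2R)-2-amino-4-(benzyloxy)-4-oxobutanoic acid | N[C@H](CC(=O)OCc1ccccc1)C(=O)O | starting material
17 | (2R)-4-(benzyloxy)-2-hydroxy-4-oxobutanoic acid | O[C@H](CC(=O)OCc1ccccc1)C(=O)O | intermediate
18 | 4-benzyl 1-[(11S)-12-(benzyloxy)-11-{(2R)-2-[(benzyloxy)carbonyl]-5-oxooxolan-2-yl}-12-oxododecyl] (2R)-2-hydroxybutanedioate | O=C(OCc1ccccc1)C[C@@H](O)C(=O)OCCCCCCCCCC[C@H](C(=O)OCc1ccccc1)[C@@]1(C(=O)OCc2ccccc2)CCC(=O)O1 | intermediate
19 | (2R)-2-[(1S)-1-carboxy-11-{[(2R)-3-carboxy-2-hydroxypropanoyl]oxy}undecyl]-5-oxooxolane-2-carboxylic acid | O=C(O)C[C@@H](O)C(=O)OCCCCCCCCCC[C@H](C(=O)O)[C@@]1(C(=O)O)CCC(=O)O1 | target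

**Step count and risks**

Total step count: 14. Longest linear sequence: 13 steps (steps 1–11, 13, 14).

Steps most likely to fail:

1. Step 10 (ring-closing metathesis). The catalyst may add first to the enol ether and rest as an unreactive alkoxycarbene, or decay to ruthenium hydrides that move the allyl double bond, so that ring closure stalls. Fallback: the same C2–C3 bond is made by anionic acylation instead of metathesis; it sets out from 8 and comes back at 15. The dianion of 8 (LiN(SiMe3)2, THF, −78 °C) is added to phenyl vinyl sulfone (Michael addition anti to the tert-butyl group) to give the sulfone acid F1. LiOH in aqueous THF and then BnBr/Cs2CO3 in DMF, as in steps 7 and 8, give the hydroxy diacid F2 and the dibenzyl ester F3. The lithium alkoxide of F3 (1 equiv LiN(SiMe3)2, −78 °C) is acylated with 1,1'-carbonyldiimidazole to the imidazole-1-carboxylate F4. Two further equivalents of LiN(SiMe3)2 generate the sulfonyl carbanion, which attacks the O-bound carbonyl in a 5-exo-trig acyl substitution to give the α-sulfonyl lactone F5. Aluminium amalgam Al(Hg) in aqueous THF removes the sulfonyl group and delivers 15.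

2. Step 9 (transfer vinylation). Alkoxide exchange at the congested tertiary hydroxyl may be slow, with competing O-acetylation by vinyl acetate or iridium-induced migration of the allyl double bond. Fallback: acetal elimination instead of transfer vinylation, from 12 back to 13. Acid-catalysed addition of 12 to ethyl vinyl ether (pyridinium p-toluenesulfonate, CH2Cl2) gives the mixed acetal F6. Me3SiOTf/Et3N (CH2Cl2, 0 °C) then ionizes the ethoxy group and removes a methyl proton (Gassman-type elimination) to give 13.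

3. Step 6 (enolate allylation). The dianion may fragment on warming, or the branched C6 substituent may erode the facial selectivity. Fallback: radical instead of enolate chemistry, from 8 back to 10. Wohl–Ziegler bromination of the captodative ring C–H of 8 (N-bromosuccinimide, AIBN, PhCF3, 80 °C) gives the bromide F7. Keck allylation (Bu3SnCH2CH=CH2, AIBN, benzene, 80 °C) then delivers the allyl group to the ring radical anti to the tert-butyl group to give 10.

**Further compounds**

F1 | step 10 | (2S)-2-[(2R,4R)-2-tert-butyl-5-oxo-4-[2-(phenylsulfonyl)ethyl]-1,3-dioxolan-4-yl]-12-chlorododecanoic acid | ClCCCCCCCCCC[C@H](C(=O)O)[C@@]1(CCS(=O)(=O)c2ccccc2)O[C@@H](C(C)(C)C)OC1=O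
F2 | step 10 | (2R,3S)-3-(10-chlorodecyl)-2-hydroxy-2-[2-(phenylsulfonyl)ethyl]butanedioic acid | ClCCCCCCCCCC[C@H](C(=O)O)[C@](O)(CCS(=O)(=O)c1ccccc1)C(=O)O
F3 | step 10 | dibenzyl (2R,3S)-3-(10-chlorodecyl)-2-hydroxy-2-[2-(phenylsulfonyl)ethyl]butanedioate | ClCCCCCCCCCC[C@H](C(=O)OCc1ccccc1)[C@](O)(CCS(=O)(=O)c1ccccc1)C(=O)OCc1ccccc1
F4 | step 10 | dibenzyl (2R,3S)-3-(10-chlorodecyl)-2-[(1H-imidazol-1-ylcarbonyl)oxy]-2-[2-(phenylsulfonyl)ethyl]butanedioate | ClCCCCCCCCCC[C@H](C(=O)OCc1ccccc1)[C@](OC(=O)n1ccnc1)(CCS(=O)(=O)c1ccccc1)C(=O)OCc1ccccc1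
F5 | step 10 | benzyl (2R)-2-[(2S)-1-(benzyloxy)-12-chloro-1-oxododecan-2-yl]-5-oxo-4-(phenylsulfonyl)oxolane-2-carboxylate (both C4 epimers) | ClCCCCCCCCCC[C@H](C(=O)OCc1ccccc1)[C@@]1(C(=O)OCc2ccccc2)CC(S(=O)(=O)c2ccccc2)C(=O)O1
F6 | step 9 | dibenzyl (2R,3S)-3-(10-chlorodecyl)-2-(1-ethoxyethoxy)-2-(prop-2-en-1-yl)butanedioate (both acetal epimers) | ClCCCCCCCCCC[C@H](C(=O)OCc1ccccc1)[C@](OC(C)OCC)(CC=C)C(=O)OCc1ccccc1
F7 | step 6 | ring C4-bromo derivative of 8 (acetal and exocyclic centres as in 8, both C4 epimers) | ClCCCCCCCCCC[C@H](C(=O)O)C1(Br)O[C@@H](C(C)(C)C)OC1=O
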